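## Analysis of the target

Target 16 is a flavone, 2-(2-hydroxy-4,5-dimethoxyphenyl)-3,7,8-trimethoxy-4H-chromen-4-one. Its 4-pyranone ring C (O1, C2, C3, C4) is fused through C4a–C8a to benzo ring A and carries ring B on C2 through the C2–C1' bond. It has no stereocentre, and the C2–C1' axis, with one ortho substituent on ring B, is not expected to be configurationally stable, so the problem is one of constitution only. Six oxygen substituents must be placed and told apart: C3, C7, C8, C4' and C5' carry methyl ethers and C2' alone carries a free hydroxyl. The sensitive parts are the pyranone, which accepts nucleophiles at C2 and can open or contract under strong base, and ring B, a 1,2,4-trioxygenated benzene that is easily oxidised once its phenol is free. The hard points are the contiguous C7/C8 oxygenation next to O1, the oxygen on C3, and the single phenol among five ethers. The strategy rests on C3: it is one carbon with one heteroatom, bonded in the skeleton only to C2 and C4. Taking it out joins C2 to C4 and leaves a 2-aryl-6,7-dimethoxybenzofuran-3-one in which both benzene rings and every other oxygen are already in place.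

## Retrosynthetic reasoning

**O–benzyl bond at C2' (16 ⇐ 15).** The free phenol is taken back to the benzyl ether 15, 2-[2-(benzyloxy)-4,5-dimethoxyphenyl]-3,7,8-trimethoxy-4H-chromen-4-one. The C2' oxygen has to stay masked through enolate, carbene and alkoxide chemistry and must remain distinct from five methyl ethers. A benzyl group does both, and the forward step, hydrogenolysis, is neutral and touches neither the methyl ethers nor the pyranone.

**C3–O bond (15 ⇐ 14).** The C3 methoxy group is exchanged for bromine, giving the 3-bromoflavone 14. The cut is made here because the one-carbon insertion below delivers C3 at the halide level. The forward reaction has to replace a halogen on an sp2 carbon by a methoxy group without adding a nucleophile to C2.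

**C2–C3 and C3–C4 bonds (14 ⇐ 10 + 11, through 12 and 13).** Both bonds to C3 are cut at once and C2 is rejoined to C4, which contracts ring C to the furan of the 3-silyloxybenzofuran 10. C3 and its bromine come from bromoform 11 through the dihalocarbene made from it. This cut is preferred to the usual O1–C2 or C2–C3 disconnections of flavones because it leaves a precursor with both arenes complete. The only constitutional question, where the carbon goes in, is answered by the structure of the fused cyclopropane 12, which can open only across the bond it shares with the furan to give the pyrylium salt 13. The forward reaction must add the carbene to the C2=C3 enol ether bond of 10 in preference to the alkoxyarenes.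

**O–Si bond (10 ⇐ 9).** The silyl enol ether is taken back to the ketone 9, 2-[2-(benzyloxy)-4,5-dimethoxyphenyl]-6,7-dimethoxy-1-benzofuran-3(2H)-one. Silylation fixes the enol form, which is aromatic, gives the carbene its electron-rich alkene and removes the labile C2 stereocentre of 9.

**C2–C1' bond (9 ⇐ 5 + 8).** The bond between the benzofuranone C2 and ring B is cut to the parent ketone 5 and the aryl bromide 8. C2 of 5 is its only enolisable carbon, so an enolate arylation is regiochemically unambiguous, and the cut divides the molecule into its ring A and ring B halves.

**O1–C2 and aryl–acyl bonds of the benzofuranone (5 ⇐ 4 ⇐ 1 + 2, through 3).** Ketone 5 opens at O1–C2 to the phenacyl chloride 4, whose acyl group is removed to give 1,2,3-trimethoxybenzene 1 and chloroacetyl chloride 2. The acylation intermediate 3 carries three methyl ethers. Chelation by the Lewis acid selects the ether next to the carbonyl for cleavage, so the same operation releases exactly the phenol that becomes O1 and leaves the C7/C8 methyl ethers of the target in place.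

**C–Br and O–benzyl bonds of ring B (8 ⇐ 7 ⇐ 6).** Bromide 8 loses its bromine to give the benzyl ether 7, which comes from 3,4-dimethoxyphenol 6. Benzylation first protects the phenol against oxidation during halogenation, and the position that must be brominated is the most activated one of 7.

## Alternatives that were turned down

**Alternative 1:** Ring C is cut at C4–C4a and O1–C8a, with ring A taken back to a dihydro level. In the forward sense the dioxinone A2 is heated to unmask its acylketene, which adds as a 1-oxadiene across the silyl enol ether bond of the cyclohexadiene A3. Loss of silanol from the cycloadduct gives the 5,6-dihydrochromenone A1.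
- For: two bonds of ring C form in one thermal step without added reagent, the two halves are joined convergently, and the C3 methoxy group is present from the start. On that last point it is stronger than the chosen route, which spends one step on exchanging bromine for methoxy.
- Against: neither A2 nor A3 is an article of commerce and each needs its own multistep preparation, whereas the chosen route starts from the aromatic compounds 1 and 6. A3 contains a second electron-rich alkene, the C7=C8 dimethoxy bond, conjugated with the enol ether, so it can also react as a diene toward the ketene. Nothing in the structure decides between the two modes. A1 must afterwards be dehydrogenated at C5–C6 in the presence of the oxidation-prone ring B.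
- Comparison: the chosen strategy keeps ring A aromatic from the first step and needs no oxidation. What it offers in place of the built-in C3 oxygen is a shorter, cheaper approach to its key-step precursor.

**Alternative 2:** Ring C is cut at C3–C4 at the 3-hydroxychromanone oxidation level. In the forward sense the dialdehyde A5 is treated with a thiazolium-derived carbene catalyst and an amine base. The carbene adds to the formyl group on ring A, and the resulting acyl anion equivalent attacks the aliphatic formyl group, closing ring C as the 3-hydroxychromanone A4.
- For: the step is catalytic, mild and metal-free, and it forms the ring and places an oxygen on C3 at once. In mildness it is at least as good as the carbene step chosen here.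
- Against: A5 contains an α-aryl-α-aryloxy acetaldehyde, which enolises very easily and is open to aldol reaction and elimination. Either formyl group can serve as the acyl anion donor, and only one choice gives the C4 ketone. A4 is formed as racemic diastereomers whose two stereocentres are then destroyed. It still needs dehydrogenation across C2–C3, O-methylation at C3 and debenzylation, three steps after the key step against two in the chosen route.
- Comparison: the chosen strategy creates no stereocentre that survives, needs no oxidation near ring B, and reaches its precursor by standard aromatic chemistry.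

**Alternative 3:** Here ring C is the starting point and ring A is cut at C7–C8 and C4a–C5. The pyranone A7 would be made from kojic acid A9 by methylation of both hydroxyls and arylation at the free position next to the ring oxygen. A7 is deprotonated at its methoxymethyl group with a lithium amide and acylated by the acetal ester A8. Acid in the same flask then releases the acetal carbon, which attacks the free pyranone position that becomes C4a, and loss of an alcohol molecule with enolisation aromatises ring A to give the 7-hydroxyflavone A6.
- For: A9 is cheap and already contains O1, C2, C3 with its oxygen, C4 and the carbon that becomes C8, so the C3 oxygen never has to be introduced. The step count is about the same as for the chosen route, and on the longest linear sequence it is probably one step shorter. The free C7 hydroxyl would be an advantage for C7 analogues. On these points it is as strong as or stronger than the chosen strategy.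
- Against: for this target the C7 hydroxyl costs an extra methylation. The cascade needs two equivalents of base, and the carbanion, α to an ether oxygen and only vinylogously stabilised, competes with addition to the electrophilic positions of another pyranone molecule. The ring closure uses the α-carbon of a vinylogous ester, a modest nucleophile, under strong acid that also threatens the benzyl ether on the very electron-rich ring B. The arylation of the pyranone with an ortho-substituted partner is not trivial.
- Comparison: the chosen strategy offers two preformed benzene rings with fixed substitution and a key step whose regiochemistry is dictated by the fused three-membered ring, not by relative rates at several acidic and electrophilic sites.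

Key step: step 7

Remark on the chemistry: the target is achiral. Compounds 9 and 12 are formed as racemates and their stereocentres disappear in steps 6 and 7, so no stereocontrol is needed.

## Route

**Step 1**
Reactants: 1 1,2,3-trimethoxybenzene; 2 chloroacetyl chloride
Product: 4 2-chloro-1-(2-hydroxy-3,4-dimethoxyphenyl)ethan-1-one, via trimethoxyphenyl chloromethyl ketone 3 (not isolated)
Conditions: AlCl3 (2.5 equiv), CH2Cl2, 0 °C to reflux; ice/aq. HCl
Reagents that add atoms: chloroacetyl chloride (compound 2), ClCC(=O)Cl
Why: Friedel–Crafts acylation at C4 of 1, para to one outer methoxy group and ortho to the other, gives 3 as its AlCl3 complex. Aluminium chelated between the carbonyl and the neighbouring methoxy oxygen then cleaves that O–CH3 bond, so only the ortho ether is lost and the phenol that becomes O1 is released in the same flask.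

**Step 2**
Reactants: 4 2-chloro-1-(2-hydroxy-3,4-dimethoxyphenyl)ethan-1-one
Product: 5 6,7-dimethoxy-1-benzofuran-3(2H)-one
Conditions: NaOAc, EtOH, reflux
Reagents that add atoms: none
Why: Intramolecular Williamson etherification: the phenoxide displaces the α-chloride in a 5-exo-tet closure. The weak acetate base limits aldol self-condensation of the product.

**Step 3**
Reactants: 6 3,4-dimethoxyphenol
Product: 7 4-(benzyloxy)-1,2-dimethoxybenzene
Conditions: BnBr, K2CO3, DMF, rt to 60 °C
Reagents that add atoms: benzyl bromide, BrCc1ccccc1
Why: Williamson O-benzylation of the phenol. The benzyl ether should survive the basic, organometallic and carbene steps and is the only ether cleaved by hydrogenolysis at the end.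

**Step 4**
Reactants: 7 4-(benzyloxy)-1,2-dimethoxybenzene
Product: 8 1-(benzyloxy)-2-bromo-4,5-dimethoxybenzene
Conditions: NBS, MeCN, 0 °C to rt
Reagents that add atoms: N-bromosuccinimide, O=C1CCC(=O)N1Br
Why: Electrophilic aromatic bromination. The carbon ortho to the benzyloxy group and para to the C2 methoxy group of 7 is the most activated and least hindered site, as in brominations of 1,2,4-trialkoxybenzenes.

**Step 5**
Reactants: 5 6,7-dimethoxy-1-benzofuran-3(2H)-one; 8 1-(benzyloxy)-2-bromo-4,5-dimethoxybenzene
Product: 9 2-[2-(benzyloxy)-4,5-dimethoxyphenyl]-6,7-dimethoxy-1-benzofuran-3(2H)-one (racemic)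
Conditions: Pd(OAc)2 (5 mol%), XPhos (10 mol%), NaOtBu (2.2 equiv), toluene, 80 °C, argon; degassed aq. NH4Cl
Reagents that add atoms: none
Why: Palladium-catalysed α-arylation of a ketone enolate (Buchwald–Hartwig type): oxidative addition of 8 to zerovalent palladium formed from Pd(OAc)2 and XPhos, exchange of bromide for the sodium enolate of 5, then C–C reductive elimination. The product is more acidic than 5 and is held as its hindered aromatic benzofuranolate, which should suppress a second arylation; the new C2 stereocentre is racemic and is removed in step 6.

**Step 6**
Reactants: 9 2-[2-(benzyloxy)-4,5-dimethoxyphenyl]-6,7-dimethoxy-1-benzofuran-3(2H)-one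
Product: 10 tert-butyl({2-[2-(benzyloxy)-4,5-dimethoxyphenyl]-6,7-dimethoxy-1-benzofuran-3-yl}oxy)dimethylsilane
Conditions: TBSOTf, Et3N, CH2Cl2, 0 °C, argon; water wash
Reagents that add atoms: tert-butyldimethylsilyl trifluoromethanesulfonate, CC(C)(C)[Si](C)(C)OS(=O)(=O)C(F)(F)F
Why: Soft enolisation and O-silylation. Enolisation of 9 is driven by aromatisation to the benzofuran and the hard silyl electrophile reacts at oxygen, giving the tetrasubstituted enol ether that the carbene needs.

**Step 7**
Reactants: 10 tert-butyl({2-[2-(benzyloxy)-4,5-dimethoxyphenyl]-6,7-dimethoxy-1-benzofuran-3-yl}oxy)dimethylsilane; 11 bromoform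
Product: 14 2-[2-(benzyloxy)-4,5-dimethoxyphenyl]-3-bromo-7,8-dimethoxy-4H-chromen-4-one, via dibromocyclopropane adduct 12 (not isolated), via 4-silyloxybenzopyrylium bromide 13 (not isolated)
Conditions: CHBr3 (4 equiv), KOtBu (5 equiv, solid, in portions), toluene–hexane, −20 °C to rt; aq. NH4Cl
Reagents that add atoms: bromoform (compound 11), BrC(Br)Br
Why: KOtBu deprotonates 11 and α-elimination of bromide gives singlet dibromocarbene, which adds in a concerted (2+1) cheletropic step to the C2=C3 bond of 10, the most electron-rich π bond in the molecule because it is a tetrasubstituted alkene bearing the ring oxygen, the silyloxy group and the aryl group. In adduct 12 the bromide on the face of the five-membered ring ionises while the fused bond cleaves in a disrotatory two-electron electrocyclic cyclopropyl-to-allyl opening, pushed by the lone pairs of O1 and of the silyloxy oxygen, to give the aromatic benzopyrylium bromide 13. Bromide then takes the silyl group from oxygen and leaves the C4 carbonyl of 14. Ring C is thus closed not by a cyclisation but by insertion of one carbon: the six-membered ring arises when the three-membered ring made in the cheletropic step opens across the bond it shares with the furan. The closest known reactions are the dihalocarbene ring expansion of cyclic silyl enol ethers to 2-halo enones and the Ciamician–Dennstedt-type expansion of benzofurans to 3-halochromenes. No stereocentre remains in 14; the two centres of 12 form as a racemic, necessarily cis-fused pair and are lost on opening. Chemoselectivity rests on the much higher nucleophilicity of the enol ether compared with the alkoxybenzene rings, which do not add dihalocarbenes, and keeping free alkoxide low by portionwise addition protects the O–Si bond. The regiochemistry is fixed because only cleavage of the fused bond gives a cation stabilised by two oxygens and releases the strain of the bicycle, which places bromine on C3.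

**Step 8**
Reactants: 14 2-[2-(benzyloxy)-4,5-dimethoxyphenyl]-3-bromo-7,8-dimethoxy-4H-chromen-4-one
Product: 15 2-[2-(benzyloxy)-4,5-dimethoxyphenyl]-3,7,8-trimethoxy-4H-chromen-4-one
Conditions: NaOMe (3 equiv), CuI (20 mol%), 1,10-phenanthroline (40 mol%), MeOH–1,4-dioxane, 95 °C, sealed tube
Reagents that add atoms: sodium methoxide, C[O-].[Na+]
Why: Ullmann-type copper-catalysed C–O coupling: a monovalent copper methoxide complex of phenanthroline inserts into the sp2 C3–Br bond and reductive elimination forms the methyl ether. The ortho-benzyloxyaryl group shields C2 and the C7/C8 methoxy groups lower the electrophilicity of the pyranone, which should disfavour conjugate attack of methoxide.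

**Step 9**
Reactants: 15 2-[2-(benzyloxy)-4,5-dimethoxyphenyl]-3,7,8-trimethoxy-4H-chromen-4-one
Product: 16 2-(2-hydroxy-4,5-dimethoxyphenyl)-3,7,8-trimethoxy-4H-chromen-4-one
Conditions: H2 (1 atm), Pd/C (10% palladium on carbon), EtOAc–MeOH, rt
Reagents that add atoms: none
Why: Hydrogenolysis of the benzyl aryl ether on palladium. Methyl ethers are inert and the tetrasubstituted C2=C3 bond of the vinylogous ester is not expected to be hydrogenated at atmospheric pressure and room temperature.

## Compound list

1 | 1,2,3-trimethoxybenzene | COc1cccc(OC)c1OC | starting material
2 | chloroacetyl chloride | ClCC(=O)Cl | starting material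
3 | 2-chloro-1-(2,3,4-trimethoxyphenyl)ethan-1-one (formed as its AlCl3 complex) | COc1ccc(C(=O)CCl)c(OC)c1OC | intermediate (not isolated)
4 | 2-chloro-1-(2-hydroxy-3,4-dimethoxyphenyl)ethan-1-one | COc1ccc(C(=O)CCl)c(O)c1OC | intermediate
5 | 6,7-dimethoxy-1-benzofuran-3(2H)-one | COc1ccc2c(c1OC)OCC2=O | intermediate
6 | 3,4-dimethoxyphenol | COc1ccc(O)cc1OC | starting material
7 | 4-(benzyloxy)-1,2-dimethoxybenzene | COc1ccc(OCc2ccccc2)cc1OC | intermediate
8 | 1-(benzyloxy)-2-bromo-4,5-dimethoxybenzene | COc1cc(Br)c(OCc2ccccc2)cc1OC | intermediate
9 | 2-[2-(benzyloxy)-4,5-dimethoxyphenyl]-6,7-dimethoxy-1-benzofuran-3(2H)-one (racemic at C2) | COc1ccc2c(c1OC)OC(c1cc(OC)c(OC)cc1OCc1ccccc1)C2=O | intermediate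
10 | tert-butyl({2-[2-(benzyloxy)-4,5-dimethoxyphenyl]-6,7-dimethoxy-1-benzofuran-3-yl}oxy)dimethylsilane | COc1ccc2c(O[Si](C)(C)C(C)(C)C)c(-c3cc(OC)c(OC)cc3OCc3ccccc3)oc2c1OC | intermediate
11 | bromoform | BrC(Br)Br | starting material
12 | 1a-[2-(benzyloxy)-4,5-dimethoxyphenyl]-1,1-dibromo-6b-{[tert-butyl(dimethyl)silyl]oxy}-3,4-dimethoxy-1a,6b-dihydro-1H-cyclopropa[b][1]benzofuran (racemic, cis-fused) | COc1ccc2c(c1OC)OC1(c3cc(OC)c(OC)cc3OCc3ccccc3)C(Br)(Br)C21O[Si](C)(C)C(C)(C)C | intermediate (not isolated)
13 | 2-[2-(benzyloxy)-4,5-dimethoxyphenyl]-3-bromo-4-{[tert-butyl(dimethyl)silyl]oxy}-7,8-dimethoxy-1-benzopyrylium bromide | COc1ccc2c(O[Si](C)(C)C(C)(C)C)c(Br)c(-c3cc(OC)c(OC)cc3OCc3ccccc3)[o+]c2c1OC.[Br-] | intermediate (not isolated)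
14 | 2-[2-(benzyloxy)-4,5-dimethoxyphenyl]-3-bromo-7,8-dimethoxy-4H-chromen-4-one | COc1cc(OCc2ccccc2)c(-c2oc3c(OC)c(OC)ccc3c(=O)c2Br)cc1OC | intermediate
15 | 2-[2-(benzyloxy)-4,5-dimethoxyphenyl]-3,7,8-trimethoxy-4H-chromen-4-one | COc1cc(OCc2ccccc2)c(-c2oc3c(OC)c(OC)ccc3c(=O)c2OC)cc1OC | intermediate
16 | 2-(2-hydroxy-4,5-dimethoxyphenyl)-3,7,8-trimethoxy-4H-chromen-4-one | COc1cc(O)c(-c2oc3c(OC)c(OC)ccc3c(=O)c2OC)cc1OC | target

## Step count and risk

Total step count: 9. Longest linear sequence: 7 steps (steps 1, 2, 5, 6, 7, 8, 9; the branch through steps 3 and 4 is equally long).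

**Step 7 (key step).** The most likely failure is cleavage of the O–Si bond by tert-butoxide before the carbene arrives. The carbene then meets an enolate and is captured at C2 without ring enlargement. The second risk is slow addition to the crowded tetrasubstituted bond next to the ortho-benzyloxyaryl group, during which the carbene is consumed by the alkoxide; opening of 12 may also be incomplete at low temperature. The fallback brings C3 in as part of an acetyl group and closes ring C oxidatively. It sets out from 1 and 7 and returns at 15. Compound 1 is acetylated with acetyl chloride and AlCl3, with the same chelation-controlled ortho-demethylation as in step 1, to give 1-(2-hydroxy-3,4-dimethoxyphenyl)ethan-1-one F1. Compound 7 is formylated under Vilsmeier–Haack conditions (POCl3, DMF) at the carbon ortho to the benzyloxy group to give 2-(benzyloxy)-4,5-dimethoxybenzaldehyde F2. Claisen–Schmidt condensation of the two (KOH, EtOH) gives (2E)-3-[2-(benzyloxy)-4,5-dimethoxyphenyl]-1-(2-hydroxy-3,4-dimethoxyphenyl)prop-2-en-1-one F3. Algar–Flynn–Oyamada oxidation (H2O2, NaOH, MeOH) closes ring C as 2-[2-(benzyloxy)-4,5-dimethoxyphenyl]-3-hydroxy-7,8-dimethoxy-4H-chromen-4-one F4, and O-methylation (MeI, K2CO3, acetone) gives 15, from which step 9 follows.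

**Step 5.** Self-condensation of the enolisable ketone 5 under base may outrun oxidative addition of the electron-rich, ortho-substituted bromide. A second arylation, or aerial oxidation at C2 of the product enolate during work-up, could also lower the return. The fallback forms the C2–C1' bond on the aromatic benzofuran by cross-coupling. It sets out from 5 and 8 and returns at 10, so step 6 is not needed. Compound 5 is silylated (TBSOTf, Et3N) to tert-butyl[(6,7-dimethoxy-1-benzofuran-3-yl)oxy]dimethylsilane F5. Its C2–H is removed with n-BuLi in THF at −78 °C and the anion is transmetalated at once with ZnCl2, before the silyl group can migrate from oxygen to carbon, giving chloro(3-{[tert-butyl(dimethyl)silyl]oxy}-6,7-dimethoxy-1-benzofuran-2-yl)zinc F6, which is not isolated. Negishi coupling with 8 (Pd(OAc)2, SPhos, THF, 50 °C) gives 10.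

**Step 8.** Methoxide may add in conjugate fashion at C2, after which ring C opens and the phenoxide recloses onto the brominated carbon (ring contraction). Reductive loss of bromine may also compete with C–O coupling. The fallback replaces the nucleophilic exchange by an oxidation of a carbon–boron bond. It sets out from 14 and returns at 15. Miyaura borylation (B2pin2, Pd(dppf)Cl2, KOAc, 1,4-dioxane, 80 °C) gives 2-[2-(benzyloxy)-4,5-dimethoxyphenyl]-7,8-dimethoxy-3-(4,4,5,5-tetramethyl-1,3,2-dioxaborolan-2-yl)-4H-chromen-4-one F7. Mild oxidation (NaBO3·4H2O, THF–H2O, rt) gives 2-[2-(benzyloxy)-4,5-dimethoxyphenyl]-3-hydroxy-7,8-dimethoxy-4H-chromen-4-one F4, the same flavonol as in the fallback to step 7, and O-methylation (MeI, K2CO3, acetone) gives 15.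

## Further compounds

F1 | step 7 | 1-(2-hydroxy-3,4-dimethoxyphenyl)ethan-1-one | COc1ccc(C(C)=O)c(O)c1OC
F2 | step 7 | 2-(benzyloxy)-4,5-dimethoxybenzaldehyde | COc1cc(C=O)c(OCc2ccccc2)cc1OC
F3 | step 7 | (2E)-3-[2-(benzyloxy)-4,5-dimethoxyphenyl]-1-(2-hydroxy-3,4-dimethoxyphenyl)prop-2-en-1-one | COc1ccc(C(=O)/C=C/c2cc(OC)c(OC)cc2OCc2ccccc2)c(O)c1OC
F4 | step 7 | 2-[2-(benzyloxy)-4,5-dimethoxyphenyl]-3-hydroxy-7,8-dimethoxy-4H-chromen-4-one | COc1cc(OCc2ccccc2)c(-c2oc3c(OC)c(OC)ccc3c(=O)c2O)cc1OC
F5 | step 5 | tert-butyl[(6,7-dimethoxy-1-benzofuran-3-yl)oxy]dimethylsilane | COc1ccc2c(O[Si](C)(C)C(C)(C)C)coc2c1OC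
F6 | step 5 | chloro(3-{[tert-butyl(dimethyl)silyl]oxy}-6,7-dimethoxy-1-benzofuran-2-yl)zinc | COc1ccc2c(O[Si](C)(C)C(C)(C)C)c([Zn]Cl)oc2c1OC
F7 | step 8 | 2-[2-(benzyloxy)-4,5-dimethoxyphenyl]-7,8-dimethoxy-3-(4,4,5,5-tetramethyl-1,3,2-dioxaborolan-2-yl)-4H-chromen-4-one | COc1cc(OCc2ccccc2)c(-c2oc3c(OC)c(OC)ccc3c(=O)c2B2OC(C)(C)C(C)(C)O2)cc1OC
A1 | alternative 1 | 2-[2-(benzyloxy)-4,5-dimethoxyphenyl]-3,7,8-trimethoxy-5,6-dihydro-4H-chromen-4-one | COC1=C(OC)c2oc(-c3cc(OC)c(OC)cc3OCc3ccccc3)c(OC)c(=O)c2CC1
A2 | alternative 1 | 6-[2-(benzyloxy)-4,5-dimethoxyphenyl]-5-methoxy-2,2-dimethyl-4H-1,3-dioxin-4-one | COC1=C(c2cc(OC)c(OC)cc2OCc2ccccc2)OC(C)(C)OC1=O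
A3 | alternative 1 | [(5,6-dimethoxycyclohexa-1,5-dien-1-yl)oxy]trimethylsilane | COC1=C(OC)C(O[Si](C)(C)C)=CCC1
A4 | alternative 2 | 2-[2-(benzyloxy)-4,5-dimethoxyphenyl]-3-hydroxy-7,8-dimethoxychroman-4-one (racemic, both C2/C3 diastereomers) | COc1ccc2c(c1OC)OC(c1cc(OC)c(OC)cc1OCc1ccccc1)C(O)C2=O
A5 | alternative 2 | 2-{1-[2-(benzyloxy)-4,5-dimethoxyphenyl]-2-oxoethoxy}-3,4-dimethoxybenzaldehyde (racemic) | COc1ccc(C=O)c(OC(C=O)c2cc(OC)c(OC)cc2OCc2ccccc2)c1OC
A6 | alternative 3 | 2-[2-(benzyloxy)-4,5-dimethoxyphenyl]-7-hydroxy-3,8-dimethoxy-4H-chromen-4-one | COc1cc(OCc2ccccc2)c(-c2oc3c(OC)c(O)ccc3c(=O)c2OC)cc1OC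
A7 | alternative 3 | 2-[2-(benzyloxy)-4,5-dimethoxyphenyl]-3-methoxy-6-(methoxymethyl)-4H-pyran-4-one | COCc1cc(=O)c(OC)c(-c2cc(OC)c(OC)cc2OCc2ccccc2)o1
A8 | alternative 3 | methyl 3,3-dimethoxypropanoate | COC(OC)CC(=O)OC
A9 | alternative 3 | kojic acid, 5-hydroxy-2-(hydroxymethyl)-4H-pyran-4-one | OCc1cc(=O)c(O)co1
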